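**Plan**

- Ring labels: in the upper chroman (O1 to C8a), ring A is the benzo ring, ring D is the aryl group on C4 and ring E is the aryl group on C3. The lower unit is a 7-hydroxyisoflavan bound through its C3 to ring D.
- Retrosynthesis: remove three benzyl ethers and the ring-E mesylate; cut the ring D–C3 bond of the isoflavan at the isoflav-3-ene level (Suzuki–Miyaura); cut C2–C3 and C4–C4a of the upper pyran; cut the ring E–vinyl bond of the stilbene (Mizoroki–Heck).
- Enabling feature: O1, C2 and ring A of the upper chroman together are an aryloxymethyl cation, and C3 and C4 with rings E and D are an (E)-stilbene, so the pyran is their cationic [4+2] adduct.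
- Forward: ring-D styrene plus ring-E iodide give the stilbene; the annulation builds the upper pyran; the ring-D bromide then takes the lower chromene, which is hydrogenated; the mesylate and the benzyl ethers come off last.
- Stereochemistry: C3 and C4 of the upper chroman arise in the annulation (chiral counter-anion for C3, trans ring closure for C4); C3 of the isoflavan arises in an iridium-catalysed asymmetric hydrogenation.

Key step: step 9

Assumption: the sense of induction of the chiral acid in step 9 and of the iridium complex in step 16 has to be found in first runs; both are accessible in either enantiomeric form, and the antipode that gives the configuration drawn is used.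

**Step 1**
Reactants: 1 4-hydroxy-2-methoxybenzaldehyde
Product: 2 5-bromo-4-hydroxy-2-methoxybenzaldehyde
Conditions: NBS (1.05 equiv), MeCN, 0 °C to rt
Reagents that add atoms: N-bromosuccinimide, O=C1CCC(=O)N1Br
Why: Electrophilic aromatic bromination should go to C5, which is ortho to the free phenol and para to the methoxy group, while C3 between the two oxygens is hindered.

**Step 2**
Reactants: 2 5-bromo-4-hydroxy-2-methoxybenzaldehyde
Product: 3 4-benzyloxy-5-bromo-2-methoxybenzaldehyde
Conditions: BnBr, K2CO3, DMF, rt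
Reagents that add atoms: benzyl bromide, BrCc1ccccc1
Why: Williamson etherification of the phenoxide; aldehyde and aryl bromide are inert to carbonate.

**Step 3**
Reactants: 3 4-benzyloxy-5-bromo-2-methoxybenzaldehyde
Product: 4 1-benzyloxy-2-bromo-4-ethenyl-5-methoxybenzene
Conditions: Ph3PCH3Br, KOtBu, THF, 0 °C to rt
Reagents that add atoms: methyltriphenylphosphonium bromide, C[P+](c1ccccc1)(c1ccccc1)c1ccccc1.[Br-]
Why: Wittig methylenation with the unstabilised ylide converts the aryl aldehyde into the styrene, and an alkoxide base avoids halogen–metal exchange at the aryl bromide.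

**Step 4**
Reactants: 5 2,6-dimethoxyphenol
Product: 6 2,6-dimethoxyphenyl methanesulfonate
Conditions: MsCl, Et3N, CH2Cl2, 0 °C
Reagents that add atoms: methanesulfonyl chloride, CS(=O)(=O)Cl
Why: O-sulfonylation of the phenol masks it and turns its oxygen from a donor into an acceptor, which is needed in steps 5 and 9.

**Step 5**
Reactants: 6 2,6-dimethoxyphenyl methanesulfonate
Product: 7 3-iodo-2,6-dimethoxyphenyl methanesulfonate
Conditions: NIS (1.0 equiv), CF3CO2H (cat.), MeCN, rt, dark
Reagents that add atoms: N-iodosuccinimide, O=C1CCC(=O)N1I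
Why: Electrophilic aromatic iodination should occur at C3, which is ortho to one methoxy group and para to the other, because the mesylated oxygen no longer directs to C4; one equivalent limits diiodination.

**Step 6**
Reactants: 4 1-benzyloxy-2-bromo-4-ethenyl-5-methoxybenzene; 7 3-iodo-2,6-dimethoxyphenyl methanesulfonate
Product: 8 (E)-1-(4-benzyloxy-5-bromo-2-methoxyphenyl)-2-(2,4-dimethoxy-3-mesyloxyphenyl)ethene
Conditions: Pd(OAc)2 (5 mol %), Bu4NCl, NaHCO3, DMF, 80 °C
Reagents that add atoms: none
Why: Mizoroki–Heck reaction without phosphine, in which zerovalent palladium inserts into the C–I bond far faster than into the electron-rich C–Br bond, and syn insertion at the terminal alkene carbon followed by syn β-hydride elimination gives the (E)-stilbene.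

**Step 7**
Reactants: 9 3-(benzyloxy)phenol
Product: 10 1-benzyloxy-3-[(methylsulfanyl)methoxy]benzene
Conditions: NaH, DMF, 0 °C; ClCH2SMe, NaI (cat.), rt
Reagents that add atoms: chloromethyl methyl sulfide, CSCCl
Why: Williamson alkylation of the phenoxide with the α-chloro sulfide under iodide catalysis gives the methylthiomethyl ether.

**Step 8**
Reactants: 10 1-benzyloxy-3-[(methylsulfanyl)methoxy]benzene
Product: 11 1-benzyloxy-3-(chloromethoxy)benzene
Conditions: SO2Cl2 (1.0 equiv), cyclohexene, CH2Cl2, −78 to 0 °C; concentrate and use at once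
Reagents that add atoms: sulfuryl chloride, ClS(Cl)(=O)=O
Why: S-chlorination of the sulfide and chloride attack at the O,S-acetal carbon (Pummerer-type fragmentation of the chlorosulfonium ion) release the chloromethyl ether; the sulfur reacts much faster than the arene at low temperature, and cyclohexene traps the methanesulfenyl chloride.

**Step 9**
Reactants: 8 (E)-1-(4-benzyloxy-5-bromo-2-methoxyphenyl)-2-(2,4-dimethoxy-3-mesyloxyphenyl)ethene; 11 1-benzyloxy-3-(chloromethoxy)benzene
Product: 14 (3R,4S)-7-benzyloxy-4-(4-benzyloxy-5-bromo-2-methoxyphenyl)-3-(2,4-dimethoxy-3-mesyloxyphenyl)chroman, via aryloxymethyl oxocarbenium ion 12 (not isolated), via C4 benzylic cation 13 (not isolated)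
Conditions: confined N-triflyl imidodiphosphorimidate acid from two 3,3'-diaryl-BINOL units (5 mol %), 11 (2 equiv) added over 8 h, CH2Cl2/toluene, −50 °C, slow argon stream
Reagents that add atoms: none
Why: Proposed new method: the imidodiphosphorimidate acid ionises the C–Cl bond of 11 by hydrogen bonding to chloride, which leaves as HCl, so that oxocarbenium ion 12 is paired only with the confined chiral anion; 12 then bonds through its CH2 carbon to the alkene carbon of 8 that carries ring E (C2–C3), the resulting cation 13 sits next to ring D, and ring A attacks it para to its benzyloxy group (C4–C4a) with loss of the proton that regenerates the acid. The closest known reaction types are the Lewis-acid oxa-Povarov annulation of aryl-substituted oxocarbenium ions with styrenes and the Prins chemistry of formaldehyde-derived oxocarbenium ions under imidodiphosphorimidate catalysis; an unsubstituted aryloxymethyl cation, a stilbene partner and control by a chiral anion have not been shown. The pyran ring, the only ring formed, closes in the second bond formation as a six-membered intramolecular Friedel–Crafts alkylation of ring A by cation 13, so the whole is a stepwise cationic [4+2]. C3 is set in the first bond formation, where the anion pocket selects the enantiotopic face of the (E)-alkene, and C4 is set at ring closure, where a half-chair with both aryl groups pseudo-equatorial gives the 3,4-trans product. The step needs the cation to form at the ring-D carbon and not at the ring-E carbon: ring D offers a para benzyloxy and a coplanar ortho methoxy donor, whereas in ring E the ortho methoxy group is twisted out of conjugation between the side chain and the mesylate, which itself withdraws inductively. Self-alkylation of the electron-rich ring of 11 is held back by its slow addition, and the bromine blocks the most nucleophilic position of ring D.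

**Step 10**
Reactants: 15 7-hydroxychroman-4-one
Product: 16 7-benzyloxychroman-4-one
Conditions: BnBr, K2CO3, DMF, 60 °C
Reagents that add atoms: benzyl bromide, BrCc1ccccc1
Why: Williamson etherification of the acidic phenol para to the ketone.

**Step 11**
Reactants: 16 7-benzyloxychroman-4-one
Product: 17 7-benzyloxy-3-bromochroman-4-one (racemic)
Conditions: CuBr2 (2.1 equiv), EtOAc/CHCl3, reflux
Reagents that add atoms: copper dibromide, Br[Cu]Br
Why: α-Bromination of the ketone by CuBr2 through its enol gives the monobromide at C3, the only enolisable carbon; the arene is a vinylogous ester and should not be brominated.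

**Step 12**
Reactants: 17 7-benzyloxy-3-bromochroman-4-one
Product: 18 7-benzyloxy-3-bromochroman-4-ol (racemic, mixture of diastereomers)
Conditions: NaBH4, MeOH/THF, 0 °C
Reagents that add atoms: none
Why: Borohydride reduction of the ketone at 0 °C gives the bromohydrin without loss of bromide; its relative configuration does not matter because C4 becomes trigonal in the next step.

**Step 13**
Reactants: 18 7-benzyloxy-3-bromochroman-4-ol
Product: 19 7-benzyloxy-3-bromo-2H-chromene
Conditions: p-TsOH·H2O (5 mol %), toluene, 90 °C, azeotropic removal of water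
Reagents that add atoms: none
Why: Acid-catalysed E1 dehydration through the benzylic cation stabilised by the para benzyloxy group can only lose the C3 proton and gives the conjugated alkenyl bromide.

**Step 14**
Reactants: 19 7-benzyloxy-3-bromo-2H-chromene
Product: 20 2-(7-benzyloxy-2H-chromen-3-yl)-4,4,5,5-tetramethyl-1,3,2-dioxaborolane
Conditions: B2pin2, Pd(dppf)Cl2 (3 mol %), KOAc, 1,4-dioxane, 85 °C
Reagents that add atoms: bis(pinacolato)diboron, CC1(C)OB(OC1(C)C)B1OC(C)(C)C(C)(C)O1
Why: Miyaura borylation of the alkenyl bromide, with acetate as a base too weak to trigger homocoupling.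

**Step 15**
Reactants: 14 (3R,4S)-7-benzyloxy-4-(4-benzyloxy-5-bromo-2-methoxyphenyl)-3-(2,4-dimethoxy-3-mesyloxyphenyl)chroman; 20 2-(7-benzyloxy-2H-chromen-3-yl)-4,4,5,5-tetramethyl-1,3,2-dioxaborolane
Product: 21 (3R,4S)-7-benzyloxy-4-[4-benzyloxy-5-(7-benzyloxy-2H-chromen-3-yl)-2-methoxyphenyl]-3-(2,4-dimethoxy-3-mesyloxyphenyl)chroman
Conditions: Pd(OAc)2 (3 mol %), SPhos (6 mol %), K3PO4, toluene/H2O, 80 °C
Reagents that add atoms: none
Why: Suzuki–Miyaura coupling in which the electron-rich biarylphosphine lets zerovalent palladium insert into the ortho-alkoxy aryl bromide, while the hindered aryl mesylate and both stereocentres are untouched.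

**Step 16**
Reactants: 21 (3R,4S)-7-benzyloxy-4-[4-benzyloxy-5-(7-benzyloxy-2H-chromen-3-yl)-2-methoxyphenyl]-3-(2,4-dimethoxy-3-mesyloxyphenyl)chroman
Product: 22 (3R,4S)-7-benzyloxy-4-{4-benzyloxy-5-[(3R)-7-benzyloxychroman-3-yl]-2-methoxyphenyl}-3-(2,4-dimethoxy-3-mesyloxyphenyl)chroman
Conditions: [Ir(cod)(L)][B(C6H3-3,5-(CF3)2)4] (2 mol %; L = chiral dicyclohexylphosphinite–oxazoline derived from threonine), H2 (50 bar), CH2Cl2, rt
Reagents that add atoms: none
Why: Iridium-catalysed asymmetric hydrogenation of an unfunctionalised trisubstituted alkene with a cationic P,N-ligand complex, a reaction established for isoflav-3-enes, adds H2 to one face of the chromene double bond and so sets the isoflavan C3 as R under catalyst control; benzyl ethers, mesylate and the remote stereocentres are unaffected.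

**Step 17**
Reactants: 22 (3R,4S)-7-benzyloxy-4-{4-benzyloxy-5-[(3R)-7-benzyloxychroman-3-yl]-2-methoxyphenyl}-3-(2,4-dimethoxy-3-mesyloxyphenyl)chroman
Product: 23 (3R,4S)-7-benzyloxy-4-{4-benzyloxy-5-[(3R)-7-benzyloxychroman-3-yl]-2-methoxyphenyl}-3-(3-hydroxy-2,4-dimethoxyphenyl)chroman
Conditions: KOH, MeOH/THF/H2O, 65 °C
Reagents that add atoms: none
Why: Alkaline cleavage of the aryl sulfonate ester frees the ring-E phenol; benzyl ethers and the three stereocentres, none of which carries an acidic hydrogen, are stable to hydroxide.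

**Step 18**
Reactants: 23 (3R,4S)-7-benzyloxy-4-{4-benzyloxy-5-[(3R)-7-benzyloxychroman-3-yl]-2-methoxyphenyl}-3-(3-hydroxy-2,4-dimethoxyphenyl)chroman
Product: 24 (3R,4S)-3-(3-hydroxy-2,4-dimethoxyphenyl)-4-{4-hydroxy-5-[(3R)-7-hydroxychroman-3-yl]-2-methoxyphenyl}chroman-7-ol
Conditions: H2 (1 atm), Pd/C (10 wt %), EtOAc/MeOH, rt
Reagents that add atoms: none
Why: Catalytic hydrogenolysis removes the three benzyl ethers under neutral conditions that leave the chroman C–O bonds, the diarylmethine and all stereocentres intact.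

**Compound list**

1 | 4-hydroxy-2-methoxybenzaldehyde | COc1cc(O)ccc1C=O | starting material
2 | 5-bromo-4-hydroxy-2-methoxybenzaldehyde | COc1cc(O)c(Br)cc1C=O | intermediate
3 | 4-benzyloxy-5-bromo-2-methoxybenzaldehyde | COc1cc(OCc2ccccc2)c(Br)cc1C=O | intermediate
4 | 1-benzyloxy-2-bromo-4-ethenyl-5-methoxybenzene | COc1cc(OCc2ccccc2)c(Br)cc1C=C | intermediate
5 | 2,6-dimethoxyphenol | COc1cccc(OC)c1O | starting material
6 | 2,6-dimethoxyphenyl methanesulfonate | COc1cccc(OC)c1OS(C)(=O)=O | intermediate
7 | 3-iodo-2,6-dimethoxyphenyl methanesulfonate | COc1ccc(I)c(OC)c1OS(C)(=O)=O | intermediate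
8 | (E)-1-(4-benzyloxy-5-bromo-2-methoxyphenyl)-2-(2,4-dimethoxy-3-mesyloxyphenyl)ethene | COc1cc(OCc2ccccc2)c(Br)cc1/C=C/c1ccc(OC)c(OS(C)(=O)=O)c1OC | intermediate
9 | 3-(benzyloxy)phenol | Oc1cccc(OCc2ccccc2)c1 | starting material
10 | 1-benzyloxy-3-[(methylsulfanyl)methoxy]benzene | CSCOc1cccc(OCc2ccccc2)c1 | intermediate
11 | 1-benzyloxy-3-(chloromethoxy)benzene | ClCOc1cccc(OCc2ccccc2)c1 | intermediate
12 | (3-benzyloxyphenyl)(methylidene)oxonium ion, paired with the imidodiphosphorimidate anion, not isolated | C=[O+]c1cccc(OCc2ccccc2)c1 | intermediate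
13 | (2R)-1-(4-benzyloxy-5-bromo-2-methoxyphenyl)-3-(3-benzyloxyphenoxy)-2-(2,4-dimethoxy-3-mesyloxyphenyl)propan-1-ylium ion, not isolated | COc1cc(OCc2ccccc2)c(Br)cc1[CH+][C@@H](COc1cccc(OCc2ccccc2)c1)c1ccc(OC)c(OS(C)(=O)=O)c1OC | intermediate
14 | (3R,4S)-7-benzyloxy-4-(4-benzyloxy-5-bromo-2-methoxyphenyl)-3-(2,4-dimethoxy-3-mesyloxyphenyl)chroman (3,4-trans) | COc1cc(OCc2ccccc2)c(Br)cc1[C@@H]1c2ccc(OCc3ccccc3)cc2OC[C@H]1c1ccc(OC)c(OS(C)(=O)=O)c1OC | intermediate
15 | 7-hydroxychroman-4-one | O=C1CCOc2cc(O)ccc12 | starting material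
16 | 7-benzyloxychroman-4-one | O=C1CCOc2cc(OCc3ccccc3)ccc12 | intermediate
17 | 7-benzyloxy-3-bromochroman-4-one (racemic) | O=C1C(Br)COc2cc(OCc3ccccc3)ccc12 | intermediate
18 | 7-benzyloxy-3-bromochroman-4-ol (racemic, diastereomer mixture) | OC1C(Br)COc2cc(OCc3ccccc3)ccc12 | intermediate
19 | 7-benzyloxy-3-bromo-2H-chromene | BrC1=Cc2ccc(OCc3ccccc3)cc2OC1 | intermediate
20 | 2-(7-benzyloxy-2H-chromen-3-yl)-4,4,5,5-tetramethyl-1,3,2-dioxaborolane | CC1(C)OB(OC1(C)C)C1=Cc2ccc(OCc3ccccc3)cc2OC1 | intermediate
21 | (3R,4S)-7-benzyloxy-4-[4-benzyloxy-5-(7-benzyloxy-2H-chromen-3-yl)-2-methoxyphenyl]-3-(2,4-dimethoxy-3-mesyloxyphenyl)chroman | COc1cc(OCc2ccccc2)c(C2=Cc3ccc(OCc4ccccc4)cc3OC2)cc1[C@@H]1c2ccc(OCc3ccccc3)cc2OC[C@H]1c1ccc(OC)c(OS(C)(=O)=O)c1OC | intermediate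
22 | (3R,4S)-7-benzyloxy-4-{4-benzyloxy-5-[(3R)-7-benzyloxychroman-3-yl]-2-methoxyphenyl}-3-(2,4-dimethoxy-3-mesyloxyphenyl)chroman | COc1cc(OCc2ccccc2)c([C@@H]2COc3cc(OCc4ccccc4)ccc3C2)cc1[C@@H]1c2ccc(OCc3ccccc3)cc2OC[C@H]1c1ccc(OC)c(OS(C)(=O)=O)c1OC | intermediate
23 | (3R,4S)-7-benzyloxy-4-{4-benzyloxy-5-[(3R)-7-benzyloxychroman-3-yl]-2-methoxyphenyl}-3-(3-hydroxy-2,4-dimethoxyphenyl)chroman | COc1cc(OCc2ccccc2)c([C@@H]2COc3cc(OCc4ccccc4)ccc3C2)cc1[C@@H]1c2ccc(OCc3ccccc3)cc2OC[C@H]1c1ccc(OC)c(O)c1OC | intermediate
24 | (3R,4S)-3-(3-hydroxy-2,4-dimethoxyphenyl)-4-{4-hydroxy-5-[(3R)-7-hydroxychroman-3-yl]-2-methoxyphenyl}chroman-7-ol | COc1cc(O)c([C@@H]2COc3cc(O)ccc3C2)cc1[C@@H]1c2ccc(O)cc2OC[C@H]1c1ccc(OC)c(O)c1OC | target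

**Step count**

Total: 18 steps. Longest linear sequence: 9 steps (steps 1, 2, 3, 6, 9, 15, 16, 17, 18; the line through steps 10 to 14 is equally long).

**Steps most likely to fail**

Step 9. The oxocarbenium ion may alkylate the electron-rich ring of its own precursor faster than it adds to the stilbene. Cation 13 may lose its C3 proton to an alkene, which erases the new stereocentre. Face selection inside the ion pair may be poor, and the cation may form in part at the ring-E carbon. The fallback uses known chemistry, the amine-catalysed formal [4+2] of an aldehyde with an ortho-quinone methide; it sets out from 3, 7 and 9 and returns at 14.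
- Acid-mediated three-component condensation of phenol 9, aldehyde 3 and sodium 4-methylbenzenesulfinate (HCO2H/H2O, rt) should give the quinone methide precursor 5-benzyloxy-2-[(4-benzyloxy-5-bromo-2-methoxyphenyl)(4-methylbenzenesulfonyl)methyl]phenol F1.
- Suzuki–Miyaura coupling of iodide 7 with (E)-2-(2-ethoxyethenyl)-4,4,5,5-tetramethyl-1,3,2-dioxaborolane (Pd(dppf)Cl2, K2CO3, dioxane/H2O) gives the enol ether 3-[(E)-2-ethoxyethenyl]-2,6-dimethoxyphenyl methanesulfonate F2. Dilute HCl in THF hydrolyses it to the arylacetaldehyde 2,6-dimethoxy-3-(2-oxoethyl)phenyl methanesulfonate F3.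
- With 2-[diphenyl(trimethylsilyloxy)methyl]pyrrolidine (20 mol %) and NaHCO3 in CH2Cl2, F1 loses sulfinate to the ortho-quinone methide and the enamine of F3 adds to it. Hemiacetal closure gives the trans lactol (3R,4S)-7-benzyloxy-4-(4-benzyloxy-5-bromo-2-methoxyphenyl)-3-(2,4-dimethoxy-3-mesyloxyphenyl)chroman-2-ol F4, as a mixture at C2.
- Ionic reduction of the lactol (Et3SiH, BF3·OEt2, CH2Cl2, −78 to −20 °C) removes the anomeric hydroxyl and delivers 14.

Step 16. The hydrogenation may stall on the hindered alkene, whose aryl group carries an ortho benzyloxy substituent, or may add to both faces with little preference. The fallback sets the isoflavan centre by dynamic kinetic resolution; it sets out from 14 and ketone 16, bypasses 20 and 21, and returns at 22.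
- Palladium-catalysed α-arylation of 16 with bromide 14 (Pd(OAc)2, P(t-Bu)3·HBF4, K3PO4, toluene, 90 °C) gives the isoflavanone (3R,4S)-7-benzyloxy-4-[4-benzyloxy-5-(7-benzyloxy-4-oxochroman-3-yl)-2-methoxyphenyl]-3-(2,4-dimethoxy-3-mesyloxyphenyl)chroman F5, epimeric at the enolisable carbon.
- Transfer hydrogenation with RuCl(p-cymene)(TsDPEN) in HCO2H/Et3N reduces one rapidly equilibrating epimer faster and gives the cis alcohol (3R,4S)-7-benzyloxy-4-{4-benzyloxy-5-[(3R,4R)-7-benzyloxy-4-hydroxychroman-3-yl]-2-methoxyphenyl}-3-(2,4-dimethoxy-3-mesyloxyphenyl)chroman F6.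
- Ionic deoxygenation of the benzylic alcohol (Et3SiH, CF3CO2H, CH2Cl2, −20 °C) gives 22.

Step 8. Sulfuryl chloride or the sulfenyl chloride may attack the electron-rich ring, and the chloromethyl ether may condense with itself on concentration. The fallback changes the leaving group so that no chlorinating reagent is needed; it sets out from 9 and returns at cation 12, and through it at 14.
- Alkylation of 9 with chloromethyl pivalate (K2CO3, NaI cat., DMF) gives the stable acyloxymethyl ether (3-benzyloxyphenoxy)methyl 2,2-dimethylpropanoate F7.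
- In step 9, F7 is added in place of 11. The same acid protonates the ester carbonyl, pivalic acid leaves, and ion 12 forms with the chiral anion as before.

**Further compounds**

F1 | step 9 | 5-benzyloxy-2-[(4-benzyloxy-5-bromo-2-methoxyphenyl)(4-methylbenzenesulfonyl)methyl]phenol (racemic) | COc1cc(OCc2ccccc2)c(Br)cc1C(c1ccc(OCc2ccccc2)cc1O)S(=O)(=O)c1ccc(C)cc1
F2 | step 9 | 3-[(E)-2-ethoxyethenyl]-2,6-dimethoxyphenyl methanesulfonate | CCO/C=C/c1ccc(OC)c(OS(C)(=O)=O)c1OC
F3 | step 9 | 2,6-dimethoxy-3-(2-oxoethyl)phenyl methanesulfonate | O=CCc1ccc(OC)c(OS(C)(=O)=O)c1OC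
F4 | step 9 | (3R,4S)-7-benzyloxy-4-(4-benzyloxy-5-bromo-2-methoxyphenyl)-3-(2,4-dimethoxy-3-mesyloxyphenyl)chroman-2-ol (mixture at C2) | COc1cc(OCc2ccccc2)c(Br)cc1[C@@H]1c2ccc(OCc3ccccc3)cc2OC(O)[C@H]1c1ccc(OC)c(OS(C)(=O)=O)c1OC
F5 | step 16 | (3R,4S)-7-benzyloxy-4-[4-benzyloxy-5-(7-benzyloxy-4-oxochroman-3-yl)-2-methoxyphenyl]-3-(2,4-dimethoxy-3-mesyloxyphenyl)chroman (epimers at the ketone α-carbon) | COc1cc(OCc2ccccc2)c(C2COc3cc(OCc4ccccc4)ccc3C2=O)cc1[C@@H]1c2ccc(OCc3ccccc3)cc2OC[C@H]1c1ccc(OC)c(OS(C)(=O)=O)c1OC
F6 | step 16 | (3R,4S)-7-benzyloxy-4-{4-benzyloxy-5-[(3R,4R)-7-benzyloxy-4-hydroxychroman-3-yl]-2-methoxyphenyl}-3-(2,4-dimethoxy-3-mesyloxyphenyl)chroman | COc1cc(OCc2ccccc2)c([C@@H]2COc3cc(OCc4ccccc4)ccc3[C@@H]2O)cc1[C@@H]1c2ccc(OCc3ccccc3)cc2OC[C@H]1c1ccc(OC)c(OS(C)(=O)=O)c1OC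
F7 | step 8 | (3-benzyloxyphenoxy)methyl 2,2-dimethylpropanoate | CC(C)(C)C(=O)OCOc1cccc(OCc2ccccc2)c1
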